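The plan treats the C3–C3' bond of the biindole as the former triple bond of a but-2-yne-1,4-diamine. Besides its partner, each of C3 and C3' is bonded only to the aryl carbon C3a (C3a') and to C2 (C2'), which sits on N1 (N1'). Both pyrrole rings are therefore cut at C3–C3a and C3'–C3a'. One palladium/hexamethylditin cascade on a symmetrical N,N'-di-Boc-N,N'-bis(5-bromo-2-iodophenyl)butynediamine should form these two bonds and close both five-membered nitrogen rings. The resulting biindolinylidene is one dehydrogenation away from the 6,6'-dibromobiindole. The benzo-ring bromines are carried through as spectators, and the C2 and C2' bromines are added last by electrophilic substitution.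

Key step: step 3

Assumption: the C3–C3' axis of the target is drawn without configuration, so axial chirality is not controlled and the target is treated as configurationally undefined.

Step 1
Reactants: 1 5-bromo-2-iodoaniline; 2 di-tert-butyl dicarbonate
Product: 3 tert-butyl (5-bromo-2-iodophenyl)carbamate
Conditions: NaN(SiMe3)2 (2.0 equiv), THF, 0 °C; then 2 (1.05 equiv), 0 °C to rt; H2O quench
Reagents that add atoms: di-tert-butyl dicarbonate (compound 2), CC(C)(C)OC(=O)OC(=O)OC(C)(C)C
Why: N-Boc carbamate formation through the preformed sodium anilide, which overcomes the low nucleophilicity of the hindered, electron-poor aniline, while the second equivalent of base holds the product as its carbamate anion and so should prevent a second acylation.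

Step 2
Reactants: 3 tert-butyl (5-bromo-2-iodophenyl)carbamate (2.1 equiv); 4 1,4-dichlorobut-2-yne
Product: 5 di-tert-butyl but-2-yne-1,4-diylbis[(5-bromo-2-iodophenyl)carbamate]
Conditions: NaH (2.05 equiv), DMF, 0 °C; then 4 (1.0 equiv), Bu4NI (10 mol %), 0 °C to rt
Reagents that add atoms: 1,4-dichlorobut-2-yne (compound 4), ClCC#CCCl
Why: Twofold SN2 N-alkylation of the carbamate anion at the two propargylic chlorides with iodide catalysis; each nitrogen can be alkylated only once, and keeping NaH slightly below the amount of carbamate leaves no free strong base to isomerise the alkyne to an allene.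

Step 3
Reactants: 5 di-tert-butyl but-2-yne-1,4-diylbis[(5-bromo-2-iodophenyl)carbamate]
Product: 7 di-tert-butyl (Z)-6,6'-dibromo-3,3'-biindolinylidene-1,1'-dicarboxylate, via (E)-alkenylstannane 6 (not isolated)
Conditions: Pd(PPh3)4 (10 mol %), Me3SnSnMe3 (1.05 equiv, syringe pump), 1,4-dioxane (0.01 M), 85 °C, argon
Reagents that add atoms: hexamethylditin, C[Sn](C)(C)[Sn](C)(C)C (its Me3Sn group appears only in intermediate 6; no atom of it remains in 7)
Why: Proposed new method: zerovalent palladium inserts into one C–I bond of 5, the arylpalladium iodide adds syn across the triple bond at the nearer alkyne carbon (first ring, 5-exo-dig, bond C3–C3a), and Me3SnSnMe3 hands a Me3Sn group to the resulting alkenylpalladium with retention, giving stannane 6 and Me3SnI. Insertion into the second C–I bond, intramolecular tin-to-palladium transfer of the alkenyl carbon to a six-membered palladacycle and reductive elimination then form C3'–C3a' and close the second five-membered ring, and the same palladacycle is reached if the second aryl iodide is stannylated before the alkenylpalladium is intercepted. The closest known reaction types are the 5-exo-dig cyclisation–anion capture of N-(2-iodoaryl)propargylamine derivatives to 3-alkylideneindolines and the Stille–Kelly ditin-mediated ring closure between two carbon–halogen bonds; their merger on one alkyne is the untested part. No stereocentre is formed; the Z geometry of C3=C3' follows from syn addition and retention in both tin steps, and since step 4 erases it, a loss of geometry costs nothing. Iodide-over-bromide selectivity rests on the weaker C–I bond, the modest reactivity of the PPh3-ligated catalyst at 85 °C and the single equivalent of ditin, which the two iodides use up. Ring closure ahead of aryl stannylation or direct aryl–aryl coupling is secured by the short N–CH2 tether (a unimolecular five-membered transition state against a bimolecular tin transfer kept slow by syringe-pump addition, and against a strained ten-membered cycloalkyne), and the base-free medium disfavours C–H palladation of the second ring.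

Step 4
Reactants: 7 di-tert-butyl (Z)-6,6'-dibromo-3,3'-biindolinylidene-1,1'-dicarboxylate
Product: 8 di-tert-butyl 6,6'-dibromo-3,3'-biindole-1,1'-dicarboxylate
Conditions: DDQ (1.1 equiv), toluene, rt to 60 °C
Reagents that add atoms: none
Why: DDQ dehydrogenation: hydride loss from the allylic, nitrogen-bearing C2–H gives a cation spread over C2, C3 and C3', and proton loss from C2' then makes both five-membered rings aromatic, so this formal 1,4-dehydrogenation is driven by the gain of two indole units and converges any material whose double bond has already moved into a ring.

Step 5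
Reactants: 8 di-tert-butyl 6,6'-dibromo-3,3'-biindole-1,1'-dicarboxylate
Product: 9 6,6'-dibromo-1H,1'H-3,3'-biindole
Conditions: K2CO3 (3 equiv), MeOH–THF, 55 °C
Reagents that add atoms: none
Why: Base-mediated carbamate methanolysis: an indole N-Boc group is an activated acyl-azole type carbamate with an indolide leaving group, so methoxide should cleave it mildly, and working without acid avoids C3 protonation of the biindole with its risk of aryl migration or oligomerisation.

Step 6
Reactants: 9 6,6'-dibromo-1H,1'H-3,3'-biindole
Product: 10 2,2',6,6'-tetrabromo-1H,1'H-3,3'-biindole
Conditions: NBS (2.0 equiv), anhydrous THF, −78 to 0 °C, dark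
Reagents that add atoms: N-bromosuccinimide, O=C1CCC(=O)N1Br
Why: Electrophilic bromination of a 3-substituted indole (attack on the enamine unit, via a 3-bromoindolenine and 1,2-shift or directly at C2): C2 is the only open pyrrole position, the 6-bromo groups deactivate the benzo rings, and the first C2 bromine deactivates its own ring, so the second equivalent should go to C2'.

Compound list
1 | 5-bromo-2-iodoaniline | Nc1cc(Br)ccc1I | starting material
2 | di-tert-butyl dicarbonate | CC(C)(C)OC(=O)OC(=O)OC(C)(C)C | starting material
3 | tert-butyl (5-bromo-2-iodophenyl)carbamate | CC(C)(C)OC(=O)Nc1cc(Br)ccc1I | intermediate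
4 | 1,4-dichlorobut-2-yne | ClCC#CCCl | starting material
5 | di-tert-butyl but-2-yne-1,4-diylbis[(5-bromo-2-iodophenyl)carbamate] | CC(C)(C)OC(=O)N(CC#CCN(C(=O)OC(C)(C)C)c1cc(Br)ccc1I)c1cc(Br)ccc1I | intermediate
6 | tert-butyl (3E)-6-bromo-3-{2-[(5-bromo-2-iodophenyl)(tert-butoxycarbonyl)amino]-1-(trimethylstannyl)ethylidene}indoline-1-carboxylate (Me3Sn cis to C3a) | CC(C)(C)OC(=O)N1C/C(c2ccc(Br)cc12)=C(/[Sn](C)(C)C)CN(C(=O)OC(C)(C)C)c1cc(Br)ccc1I | intermediate
7 | di-tert-butyl (Z)-6,6'-dibromo-3,3'-biindolinylidene-1,1'-dicarboxylate (two N-Boc-6-bromoindolines joined by C3=C3', with C3a and C3a' on the same side) | CC(C)(C)OC(=O)N1C/C(c2ccc(Br)cc12)=C2\CN(C(=O)OC(C)(C)C)c3cc(Br)ccc23 | intermediate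
8 | di-tert-butyl 6,6'-dibromo-3,3'-biindole-1,1'-dicarboxylate | CC(C)(C)OC(=O)n1cc(-c2cn(C(=O)OC(C)(C)C)c3cc(Br)ccc23)c2ccc(Br)cc12 | intermediate
9 | 6,6'-dibromo-1H,1'H-3,3'-biindole | Brc1ccc2c(-c3c[nH]c4cc(Br)ccc34)c[nH]c2c1 | intermediate
10 | 2,2',6,6'-tetrabromo-1H,1'H-3,3'-biindole | Brc1ccc2c(-c3c(Br)[nH]c4cc(Br)ccc34)c(Br)[nH]c2c1 | target

Total step count: 6
Longest linear sequence: 6 steps (1 to 10)

Steps most likely to fail

1. Step 3.
- What may go wrong:
  - tin transfer to the arylpalladium before it has cyclised
  - palladium-catalysed distannylation of the triple bond
  - slow transmetalation at the crowded, fully substituted alkenyl carbon, with protodemetalation or methyl transfer taking over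
  - 1,4-migration of palladium to C4
  - insertion into the C–Br bonds once the iodides are consumed
- Fallback (known chemistry): set out from 5 and make the same two bonds by tin hydride mediated aryl radical cyclisation, as established for N-propargyl and N-allyl 2-haloanilides, using Bu3SnH (2.1 equiv, slow addition), AIBN, toluene, 85 °C. Selective iodine abstraction, 5-exo-dig attack on the alkyne and hydrogen transfer should be followed by 5-exo-trig attack of the second aryl radical on the new trisubstituted alkene. This should give di-tert-butyl 6,6'-dibromo-3,3'-biindoline-1,1'-dicarboxylate F1 as a mixture of diastereomers whose stereocentres are erased next. DDQ (2.2 equiv) in hot toluene dehydrogenates both indoline rings, and the route is rejoined at 8.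

2. Step 6.
- What may go wrong:
  - further bromination of the benzo rings or of nitrogen
  - oxidation at C2 by adventitious water
  - decay of the light- and acid-sensitive product during isolation
- Fallback: set out from 8 and replace electrophilic substitution by carbamate-directed C2 metalation. LiN(iPr)2 (2.4 equiv), THF, −78 °C, then 1,2-dibromo-1,1,2,2-tetrachloroethane should give di-tert-butyl 2,2',6,6'-tetrabromo-3,3'-biindole-1,1'-dicarboxylate F2. An amide base does not exchange the aryl bromides. Methanolysis with K2CO3 in MeOH–THF at rt removes both Boc groups, and the route is rejoined at 10.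

3. Step 4.
- What may go wrong:
  - sluggish hydride abstraction, because the carbamate lowers the donor strength of nitrogen
  - covalent adduct formation between DDQ and the strained, electron-rich alkene
- Fallback: set out from 7 and deprotect first. TFA in CH2Cl2 (0 °C to rt, basic work-up) removes both Boc groups and moves the double bond into one ring under acid catalysis. This should give racemic 6-bromo-3-(6-bromoindolin-3-yl)-1H-indole F3. Its free indoline ring is then dehydrogenated with activated MnO2 in CH2Cl2 at rt, and the route is rejoined at 9, with 8 and step 5 bypassed.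

Further compounds
F1 | step 3 | di-tert-butyl 6,6'-dibromo-3,3'-biindoline-1,1'-dicarboxylate (mixture of meso and racemic diastereomers, configuration not defined) | CC(C)(C)OC(=O)N1CC(C2CN(C(=O)OC(C)(C)C)c3cc(Br)ccc23)c2ccc(Br)cc12
F2 | step 6 | di-tert-butyl 2,2',6,6'-tetrabromo-3,3'-biindole-1,1'-dicarboxylate | CC(C)(C)OC(=O)n1c(Br)c(-c2c(Br)n(C(=O)OC(C)(C)C)c3cc(Br)ccc23)c2ccc(Br)cc12
F3 | step 4 | 6-bromo-3-(6-bromoindolin-3-yl)-1H-indole (racemic) | Brc1ccc2c(c1)NCC2c1c[nH]c2cc(Br)ccc12
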